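The theta run creeps to 32.2% Prd by 6.00 min, and its charges give c(Sub2)/c(Sub) = 33.3%, so I read one Sub2 spent per Prd, with Sub2 as the limiting reagent. The eta run has a ratio of 154%, yet it flattens at a reading of 90.4% with 10.7% Sub unreacted, so I take that level as a stall, with Ctl lost to Zed through Sub2.

all flasks: Sub 0.078 M; Ctl 0.41 µM

| run | Sub2 | remark | time |
|---|---|---|---|
| theta | 0.026 M | run made earlier |  |
| eta | 0.12 M | run made earlier |  |
| cedar | 0.0400 M |  | 12 min |
| elm | 0.0800 M |  | 12 min |
| larch | 0.150 M |  | 12 min |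

| run | time / min | Prd / % | Sub / % |
|---|---|---|---|
| theta | 0.417 | 6.3 | 92.0 |
| theta | 1.33 | 19.5 | 80.0 |
| theta | 2.00 | 24.2 | 76.3 |
| theta | 3.00 | 28.0 | 71.9 |
| theta | 5.00 | 31.3 | 67.2 |
| theta | 6.00 | 32.2 | 66.6 |
| eta | 1.00 | 40.8 | 60.2 |
| eta | 2.00 | 66.1 | 35.2 |
| eta | 3.00 | 78.0 | 22.1 |
| eta | 4.00 | 86.6 | 15.3 |
| eta | 5.00 | 87.8 | 10.8 |
| eta | 6.00 | 90.4 | 10.7 |

(scatter of a reading: 1 percentage point)

- reactions considered so far: Sub + Ctl <-> Imd; Sub2 + Imd <-> Imd2; Sub2 + Ctl -> Zed; Imd2 -> Ctl + Prd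
- "hardly changes" means that all values lie within two and a half points (for a concentration: within two and a half percent of the largest)

1. amount of Prd at the end, in percent of the Sub charged for cedar, elm, larch, in this order
2. the shape of the row from first to last (hardly changes / falls, then rises / rises all the way / rises, then falls / falls all the way)

Cedar's charge ratio is 51.3%: c(Sub2) over c(Sub) at the start, the Prd its Sub2 can pay for at one Sub2 each. Elm's ratio is 103% and larch's is 192%, and both stand above eta's stall. So I put cedar at its ratio and the other two near the stall. Elm's ratio is smaller than larch's, so I set elm a little lower, and the row rises.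

The forecast gives 51%, 85% and 91%, rises all the way, noting of eta that “the reaction stalls near 90”.

The flasks give 51.1%, 88.7% and 92.7%, rises all the way.

    Sub + Ctl ⇌ Imd (K = 30.1 M⁻¹, k = 4.29 × 10⁶ M⁻¹ s⁻¹)
    Sub2 + Imd ⇌ Imd2 (K = 18.3 M⁻¹, k = 4.12 × 10⁶ M⁻¹ s⁻¹)
    Sub2 + Ctl → Zed (k = 0.215 M⁻¹ s⁻¹)
    Imd2 → Ctl + Prd (k = 2610 s⁻¹)

In cedar the slowest mode of the whole flask has a half-life of 1.52 min at 12.0 min, shorter than the 12 min of the run, and Prd goes from 51.1% at 12.0 min, with 0.31% of the Sub2 charge left, to 51.3% at 120 min, with 0% left, which stands at the ratio 51.3%. In larch the ratio, cedar's scaled by the Sub2 charges, is 192%, which turns Prd 92.7% into a spend of 48.2% of its Sub2 and leaves 52% of its charge.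

The data were generated by integration for an exercise; scatter was added.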